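**Retrosynthetic overview**
1. The target comes from a fully protected flavone (four MOM ethers, one TES ether) by one acid step. Its isopropenyl group comes from a methyl ketone, and that from a methyl carbinol which is kept until ring C is closed, so that no oxidation is run beside a free, electron-rich phenol.
2. Ring C, the last ring formed, is closed by 6-endo addition of the C8a phenol to an aryl ynone; the ynone comes from the ring B acetylide and a C4a aldehyde that this phenol directs into its only free ortho position.
3. The strategy rests on this feature: C1'' is a CH2 joining C8 of ring A to the stereocentre C2'', and C8a, next to C8, carries the ring oxygen O1. The array O1–C8a–C8–C1''–C2'' is the footprint of a ring A ortho-quinone methide captured at its CH2 by an aldehyde enamine.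
4. Key disconnection C1''–C2'': a chroman-2-ol (a temporary ring on ring A, formed first and opened by MeMgBr) from a 2-(tosylmethyl)phenol and 5-methyl-5-(triethylsilyloxy)hexanal under a chiral secondary amine. Its lactol carbon becomes the isopropenyl carbon and its ring oxygen becomes O1, the only free phenol.
5. Building blocks: the sulfone from 2,4,6-trihydroxybenzaldehyde, the aldehyde from hex-5-en-2-one, the ring B alkyne from 2,4-dihydroxybenzaldehyde; rings A and B are bought.

Key step: step 8

Assumption: the side chain is numbered from ring A (C1'' the CH2 on C8, C2'' the stereocentre, which is R in the target); the S catalyst is chosen because its usual enamine shielding model predicts the R centre, and the R catalyst would be used if the opposite sense were found.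

**Step 1**
Reactants: 1 2,4,6-trihydroxybenzaldehyde
Product: 2 2-hydroxy-4,6-bis(methoxymethoxy)benzaldehyde
Conditions: MOMCl (2.2 equiv), i-Pr2NEt (2.5 equiv), CH2Cl2, 0 °C to rt
Reagents that add atoms: chloromethyl methyl ether, COCCl
Why: O-alkylation of phenols by the chloromethyl ether (MOM protection) should stop at the bis-ether, because the last hydroxyl is hydrogen-bonded to the formyl oxygen and is the least nucleophilic of the three.

**Step 2**
Reactants: 2 2-hydroxy-4,6-bis(methoxymethoxy)benzaldehyde
Product: 3 2-(hydroxymethyl)-3,5-bis(methoxymethoxy)phenol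
Conditions: NaBH4, THF/MeOH, 0 °C; pH 7 work-up, used crude
Reagents that add atoms: none
Why: Hydride reduction of the aldehyde by NaBH4 leaves the MOM ethers alone, and cold, neutral handling keeps the ionisable, electron-rich salicyl alcohol from self-condensing.

**Step 3**
Reactants: 3 2-(hydroxymethyl)-3,5-bis(methoxymethoxy)phenol
Product: 4 3,5-bis(methoxymethoxy)-2-[(4-methylbenzenesulfonyl)methyl]phenol
Conditions: p-TolSO2Na (3 equiv), AcOH, THF/H2O, 0 °C to rt
Reagents that add atoms: sodium p-toluenesulfinate, Cc1ccc(cc1)S(=O)[O-].[Na+]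
Why: SN1-type substitution of a benzylic alcohol by sulfinate (S-alkylation to the sulfone): the three oxygen substituents let a weak acid ionise the C–OH bond, an excess of the soft sulfur nucleophile should trap the cation faster than the ring of a second molecule can, and aryl MOM ethers withstand acetic acid at room temperature.

**Step 4**
Reactants: 5 hex-5-en-2-one
Product: 6 2-methylhex-5-en-2-ol
Conditions: MeMgBr (1.2 equiv), Et2O, 0 °C; aq. NH4Cl
Reagents that add atoms: methylmagnesium bromide, C[Mg]Br
Why: Grignard addition to the ketone gives the tertiary alcohol that becomes the C(CH3)2OH end of the side chain.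

**Step 5**
Reactants: 6 2-methylhex-5-en-2-ol
Product: 7 triethyl[(2-methylhex-5-en-2-yl)oxy]silane
Conditions: TESOTf (1.2 equiv), 2,6-lutidine (1.5 equiv), CH2Cl2, 0 °C
Reagents that add atoms: triethylsilyl trifluoromethanesulfonate, CC[Si](CC)(CC)OS(=O)(=O)C(F)(F)F
Why: Silylation with a silyl triflate and a hindered pyridine base is the standard way to cap a tertiary alcohol, and the TES ether keeps the later hydroxy aldehyde from closing to a lactol while still falling off in the final acid step.

**Step 6**
Reactants: 7 triethyl[(2-methylhex-5-en-2-yl)oxy]silane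
Product: 9 5-methyl-5-(triethylsilyloxy)hexan-1-ol, via alkylborane 8 (not isolated)
Conditions: 9-BBN, THF, 0 °C to rt; then NaOH (3 M aq), H2O2 (30%), 0 °C to rt
Reagents that add atoms: 9-borabicyclo[3.3.1]nonane, B1C2CCCC1CCC2 (boron in 8 only); hydrogen peroxide, OO
Why: Hydroboration–oxidation, in which the bulky borane places boron on the terminal carbon (anti-Markovnikov) and alkaline peroxide replaces boron by hydroxyl.

**Step 7**
Reactants: 9 5-methyl-5-(triethylsilyloxy)hexan-1-ol
Product: 10 5-methyl-5-(triethylsilyloxy)hexanal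
Conditions: TEMPO (10 mol%), PhI(OAc)2 (1.1 equiv), CH2Cl2, rt
Reagents that add atoms: none
Why: Oxoammonium (TEMPO) oxidation with PhI(OAc)2 as terminal oxidant takes a primary alcohol to the aldehyde without over-oxidation, and the tertiary silyl ether tolerates the acetic acid that is formed.

**Step 8**
Reactants: 4 3,5-bis(methoxymethoxy)-2-[(4-methylbenzenesulfonyl)methyl]phenol; 10 5-methyl-5-(triethylsilyloxy)hexanal (2.5 equiv)
Product: 13 (3R)-5,7-bis(methoxymethoxy)-3-[3-methyl-3-(triethylsilyloxy)butyl]chroman-2-ol (both C2 epimers), via ortho-quinone methide 11 (not isolated), via open hydroxy aldehyde 12 (not isolated)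
Conditions: (S)-α,α-diphenylprolinol trimethylsilyl ether (20 mol%), aq. NaHCO3 (5%), CH2Cl2, 0 °C to rt
Reagents that add atoms: none
Why: NaHCO3 deprotonates the phenol of 4 and p-toluenesulfinate leaves by 1,4-elimination to give ortho-quinone methide 11, while 10 condenses with the secondary amine to the E-enamine, whose nucleophilic carbon (the aldehyde alpha carbon) adds to the exocyclic CH2 of 11 in a Michael-type step driven by rearomatisation of ring A. Hydrolysis of the resulting iminium ion returns the catalyst and gives 12, which closes to 13. The closest known reaction type is the diarylprolinol silyl ether catalysed formal [4+2] annulation of aldehydes with ortho-quinone methides released in situ from 2-(sulfonylalkyl)phenols, which gives chroman-2-ols. The pyran ring is closed after the C–C bond by 6-exo-trig addition of the phenol oxygen to the aldehyde carbon (hemiacetal formation), so the annulation is a stepwise, formally inverse-demand hetero-[4+2] closure. The new stereocentre C3 (C2'' of the target) is set by the catalyst, whose diphenyl(trimethylsilyloxy)methyl group blocks one face of the enamine, so that the S catalyst should give the 3R centre as in its Michael additions of aldehydes, whereas the lactol carbon forms as a mixture that is erased later. The step needs C-alkylation of the enamine to win over self-condensation of 11 and N-alkylation of the catalyst, which should be helped by the two MOM-oxy groups that stabilise 11, by its slow release in the two-phase medium and by the excess of 10; only the enamine face matters because the CH2 terminus of 11 is not prostereogenic.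

**Step 9**
Reactants: 13 (3R)-5,7-bis(methoxymethoxy)-3-[3-methyl-3-(triethylsilyloxy)butyl]chroman-2-ol
Product: 15 2-[(2R)-2-(1-hydroxyethyl)-5-methyl-5-(triethylsilyloxy)hexyl]-3,5-bis(methoxymethoxy)phenol (both carbinol epimers), via ring-opened aldehyde magnesium phenoxide 14 (not isolated)
Conditions: MeMgBr (4 equiv), THF, 0 °C to rt; aq. NH4Cl
Reagents that add atoms: methylmagnesium bromide, C[Mg]Br (magnesium and bromine in 14 only)
Why: Grignard addition to a lactol: the first equivalent deprotonates 13, the magnesium lactolate opens to the formyl-bearing bromomagnesium phenoxide 14 and a second equivalent adds to its aldehyde faster than it can enolise, so C2'' is kept while the new carbinol centre forms as a mixture that the later oxidation removes.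

**Step 10**
Reactants: 15 2-[(2R)-2-(1-hydroxyethyl)-5-methyl-5-(triethylsilyloxy)hexyl]-3,5-bis(methoxymethoxy)phenol
Product: 17 2-hydroxy-3-[(2R)-2-(1-hydroxyethyl)-5-methyl-5-(triethylsilyloxy)hexyl]-4,6-bis(methoxymethoxy)benzaldehyde, via hydroxymethyl phenol 16 (not isolated)
Conditions: MgCl2 (3 equiv), Et3N (6 equiv), (CH2O)n (8 equiv), THF, reflux
Reagents that add atoms: formaldehyde (as paraformaldehyde), C=O
Why: Magnesium-mediated ortho-formylation of a phenol (Casnati–Skattebøl): the magnesium phenoxide delivers formaldehyde to its only free ortho carbon, the future C4a, to give 16, which a second formaldehyde oxidises by Oppenauer-type hydride transfer, while the chelate-directed mechanism leaves the CH between the two MOM ethers and the un-ionised secondary alcohol alone.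

**Step 11**
Reactants: 18 2,4-dihydroxybenzaldehyde
Product: 19 2,4-bis(methoxymethoxy)benzaldehyde
Conditions: NaH (2.5 equiv), MOMCl (2.5 equiv), DMF, 0 °C to rt
Reagents that add atoms: chloromethyl methyl ether, COCCl
Why: O-alkylation of the sodium phenoxides (MOM protection), with a strong base because the hydrogen-bonded hydroxyl ortho to the formyl group must react as well.

**Step 12**
Reactants: 19 2,4-bis(methoxymethoxy)benzaldehyde
Product: 20 1-ethynyl-2,4-bis(methoxymethoxy)benzene
Conditions: dimethyl (1-diazo-2-oxopropyl)phosphonate (1.3 equiv), K2CO3 (2 equiv), MeOH, 0 °C to rt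
Reagents that add atoms: dimethyl (1-diazo-2-oxopropyl)phosphonate, CC(=O)C(=[N+]=[N-])P(=O)(OC)OC
Why: Ohira–Bestmann variant of the Seyferth–Gilbert homologation, in which methanolysis of the reagent frees the diazomethylphosphonate anion that turns the aldehyde into the terminal alkyne by olefination, loss of N2 and 1,2-shift, under basic conditions that cannot touch the MOM ethers.

**Step 13**
Reactants: 17 2-hydroxy-3-[(2R)-2-(1-hydroxyethyl)-5-methyl-5-(triethylsilyloxy)hexyl]-4,6-bis(methoxymethoxy)benzaldehyde; 20 1-ethynyl-2,4-bis(methoxymethoxy)benzene (3.5 equiv)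
Product: 22 2-{3-[2,4-bis(methoxymethoxy)phenyl]-1-hydroxyprop-2-yn-1-yl}-6-[(2R)-2-(1-hydroxyethyl)-5-methyl-5-(triethylsilyloxy)hexyl]-3,5-bis(methoxymethoxy)phenol (mixture of diastereomers), via lithium acetylide 21 (not isolated)
Conditions: 20, n-BuLi (3.4 equiv), THF, −78 °C; then 17, −78 to 0 °C; pH 7 buffer, used crude
Reagents that add atoms: n-butyllithium, [Li]CCCC (lithium in 21 only)
Why: 1,2-Addition of a lithium acetylide to an aldehyde, in which two equivalents are spent on the phenol and the alcohol of 17 (the alkyne is re-formed and recovered) and a third adds to the formyl group; the acid-labile ortho-hydroxybenzylic alcohol is not purified.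

**Step 14**
Reactants: 22 the triol from step 13
Product: 23 3-[2,4-bis(methoxymethoxy)phenyl]-1-{2-hydroxy-3-[(2R)-2-(1-hydroxyethyl)-5-methyl-5-(triethylsilyloxy)hexyl]-4,6-bis(methoxymethoxy)phenyl}prop-2-yn-1-one (both carbinol epimers)
Conditions: MnO2 (activated, 20 equiv), CH2Cl2, rt
Reagents that add atoms: none
Why: MnO2 oxidation is selective for the benzylic, propargylic alcohol and should give the ynone while leaving the saturated secondary alcohol, whose oxidation is wanted only later, untouched.

**Step 15**
Reactants: 23 the ortho-hydroxyaryl ynone from step 14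
Product: 24 2-[2,4-bis(methoxymethoxy)phenyl]-8-[(2R)-2-(1-hydroxyethyl)-5-methyl-5-(triethylsilyloxy)hexyl]-5,7-bis(methoxymethoxy)-4H-chromen-4-one (both carbinol epimers)
Conditions: K2CO3 (2 equiv), acetone, rt to 40 °C
Reagents that add atoms: none
Why: Intramolecular oxa-Michael addition of the phenoxide to the ynone (6-endo-dig, favoured in an aprotic medium) closes ring C as the flavone, and since the other ortho oxygen is a MOM ether only the phenol released from the lactol can cyclise, which puts the side chain on C8.

**Step 16**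
Reactants: 24 the flavone carbinol from step 15
Product: 25 8-[(2R)-2-acetyl-5-methyl-5-(triethylsilyloxy)hexyl]-2-[2,4-bis(methoxymethoxy)phenyl]-5,7-bis(methoxymethoxy)-4H-chromen-4-one
Conditions: Dess–Martin periodinane (1.5 equiv), CH2Cl2, 0 °C to rt
Reagents that add atoms: none
Why: Dess–Martin oxidation of the secondary alcohol merges the two carbinol epimers into one methyl ketone, with no free phenol left to be oxidised and under near-neutral conditions that should not epimerise C2'' next to the new carbonyl.

**Step 17**
Reactants: 25 the methyl ketone from step 16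
Product: 26 2-[2,4-bis(methoxymethoxy)phenyl]-5,7-bis(methoxymethoxy)-8-[(2R)-5-methyl-2-(prop-1-en-2-yl)-5-(triethylsilyloxy)hexyl]-4H-chromen-4-one
Conditions: Cp2Ti(μ-Cl)(μ-CH2)AlMe2 (Tebbe reagent, 1.3 equiv), pyridine, THF/toluene, −40 to 0 °C
Reagents that add atoms: Tebbe reagent Cp2Ti(μ-Cl)(μ-CH2)AlMe2, C[Al-]1(C)C[Ti]([Cl+]1)(C1C=CC=C1)C1C=CC=C1
Why: Tebbe methylenation transfers CH2 from titanium to the ketone carbon by [2+2] addition and cycloreversion without any base, so C2'' cannot enolise, and a ketone reacts well below the temperature at which the vinylogous-ester carbonyl C4 of the flavone would.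

**Step 18**
Reactants: 26 the protected isopropenyl flavone from step 17
Product: 27 2-(2,4-dihydroxyphenyl)-5,7-dihydroxy-8-[(2R)-5-hydroxy-5-methyl-2-(prop-1-en-2-yl)hexyl]-4H-chromen-4-one
Conditions: HCl (3 M aq)/MeOH (1:4), rt to 40 °C, stopped at full conversion
Reagents that add atoms: none
Why: Acid-catalysed acetal exchange with methanol removes the four MOM ethers and solvolyses the tertiary TES ether in the same pot, and dilute acid at low temperature is chosen so that acetal cleavage should outrun protonation of the isopropenyl group.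

**Compound list**
1 | 2,4,6-trihydroxybenzaldehyde | O=Cc1c(O)cc(O)cc1O | starting material
2 | 2-hydroxy-4,6-bis(methoxymethoxy)benzaldehyde | O=Cc1c(O)cc(OCOC)cc1OCOC | intermediate
3 | 2-(hydroxymethyl)-3,5-bis(methoxymethoxy)phenol | OCc1c(O)cc(OCOC)cc1OCOC | intermediate
4 | 3,5-bis(methoxymethoxy)-2-[(4-methylbenzenesulfonyl)methyl]phenol | Cc1ccc(cc1)S(=O)(=O)Cc1c(O)cc(OCOC)cc1OCOC | intermediate
5 | hex-5-en-2-one | CC(=O)CCC=C | starting material
6 | 2-methylhex-5-en-2-ol | CC(C)(O)CCC=C | intermediate
7 | triethyl[(2-methylhex-5-en-2-yl)oxy]silane | CC[Si](CC)(CC)OC(C)(C)CCC=C | intermediate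
8 | 9-[5-methyl-5-(triethylsilyloxy)hexyl]-9-borabicyclo[3.3.1]nonane | CC[Si](CC)(CC)OC(C)(C)CCCCB1C2CCCC1CCC2 | intermediate (not isolated)
9 | 5-methyl-5-(triethylsilyloxy)hexan-1-ol | CC[Si](CC)(CC)OC(C)(C)CCCCO | intermediate
10 | 5-methyl-5-(triethylsilyloxy)hexanal | CC[Si](CC)(CC)OC(C)(C)CCCC=O | intermediate
11 | 3,5-bis(methoxymethoxy)-6-methylidenecyclohexa-2,4-dien-1-one (ortho-quinone methide) | C=C1C(=O)C=C(OCOC)C=C1OCOC | intermediate (not isolated)
12 | (2R)-2-{[2-hydroxy-4,6-bis(methoxymethoxy)phenyl]methyl}-5-methyl-5-(triethylsilyloxy)hexanal | O=C[C@H](CCC(C)(C)O[Si](CC)(CC)CC)Cc1c(O)cc(OCOC)cc1OCOC | intermediate (not isolated)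
13 | (3R)-5,7-bis(methoxymethoxy)-3-[3-methyl-3-(triethylsilyloxy)butyl]chroman-2-ol, both C2 epimers | OC1Oc2cc(OCOC)cc(OCOC)c2C[C@H]1CCC(C)(C)O[Si](CC)(CC)CC | intermediate
14 | bromomagnesium 2-[(2R)-2-formyl-5-methyl-5-(triethylsilyloxy)hexyl]-3,5-bis(methoxymethoxy)phenolate | O=C[C@H](CCC(C)(C)O[Si](CC)(CC)CC)Cc1c(O[Mg]Br)cc(OCOC)cc1OCOC | intermediate (not isolated)
15 | 2-[(2R)-2-(1-hydroxyethyl)-5-methyl-5-(triethylsilyloxy)hexyl]-3,5-bis(methoxymethoxy)phenol, both carbinol epimers | CC(O)[C@H](CCC(C)(C)O[Si](CC)(CC)CC)Cc1c(O)cc(OCOC)cc1OCOC | intermediate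
16 | 2-(hydroxymethyl)-6-[(2R)-2-(1-hydroxyethyl)-5-methyl-5-(triethylsilyloxy)hexyl]-3,5-bis(methoxymethoxy)phenol | CC(O)[C@H](CCC(C)(C)O[Si](CC)(CC)CC)Cc1c(O)c(CO)c(OCOC)cc1OCOC | intermediate (not isolated)
17 | 2-hydroxy-3-[(2R)-2-(1-hydroxyethyl)-5-methyl-5-(triethylsilyloxy)hexyl]-4,6-bis(methoxymethoxy)benzaldehyde | CC(O)[C@H](CCC(C)(C)O[Si](CC)(CC)CC)Cc1c(O)c(C=O)c(OCOC)cc1OCOC | intermediate
18 | 2,4-dihydroxybenzaldehyde | O=Cc1ccc(O)cc1O | starting material
19 | 2,4-bis(methoxymethoxy)benzaldehyde | O=Cc1ccc(OCOC)cc1OCOC | intermediate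
20 | 1-ethynyl-2,4-bis(methoxymethoxy)benzene | C#Cc1ccc(OCOC)cc1OCOC | intermediate
21 | lithium [2,4-bis(methoxymethoxy)phenyl]acetylide | [Li]C#Cc1ccc(OCOC)cc1OCOC | intermediate (not isolated)
22 | 2-{3-[2,4-bis(methoxymethoxy)phenyl]-1-hydroxyprop-2-yn-1-yl}-6-[(2R)-2-(1-hydroxyethyl)-5-methyl-5-(triethylsilyloxy)hexyl]-3,5-bis(methoxymethoxy)phenol, mixture of diastereomers | CC(O)[C@H](CCC(C)(C)O[Si](CC)(CC)CC)Cc1c(O)c(C(O)C#Cc2ccc(OCOC)cc2OCOC)c(OCOC)cc1OCOC | intermediate
23 | 3-[2,4-bis(methoxymethoxy)phenyl]-1-{2-hydroxy-3-[(2R)-2-(1-hydroxyethyl)-5-methyl-5-(triethylsilyloxy)hexyl]-4,6-bis(methoxymethoxy)phenyl}prop-2-yn-1-one | CC(O)[C@H](CCC(C)(C)O[Si](CC)(CC)CC)Cc1c(O)c(C(=O)C#Cc2ccc(OCOC)cc2OCOC)c(OCOC)cc1OCOC | intermediate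
24 | 2-[2,4-bis(methoxymethoxy)phenyl]-8-[(2R)-2-(1-hydroxyethyl)-5-methyl-5-(triethylsilyloxy)hexyl]-5,7-bis(methoxymethoxy)-4H-chromen-4-one | CC(O)[C@H](CCC(C)(C)O[Si](CC)(CC)CC)Cc1c(OCOC)cc(OCOC)c2c(=O)cc(-c3ccc(OCOC)cc3OCOC)oc12 | intermediate
25 | 8-[(2R)-2-acetyl-5-methyl-5-(triethylsilyloxy)hexyl]-2-[2,4-bis(methoxymethoxy)phenyl]-5,7-bis(methoxymethoxy)-4H-chromen-4-one | CC(=O)[C@H](CCC(C)(C)O[Si](CC)(CC)CC)Cc1c(OCOC)cc(OCOC)c2c(=O)cc(-c3ccc(OCOC)cc3OCOC)oc12 | intermediate
26 | 2-[2,4-bis(methoxymethoxy)phenyl]-5,7-bis(methoxymethoxy)-8-[(2R)-5-methyl-2-(prop-1-en-2-yl)-5-(triethylsilyloxy)hexyl]-4H-chromen-4-one | C=C(C)[C@H](CCC(C)(C)O[Si](CC)(CC)CC)Cc1c(OCOC)cc(OCOC)c2c(=O)cc(-c3ccc(OCOC)cc3OCOC)oc12 | intermediate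
27 | 2-(2,4-dihydroxyphenyl)-5,7-dihydroxy-8-[(2R)-5-hydroxy-5-methyl-2-(prop-1-en-2-yl)hexyl]-4H-chromen-4-one | C=C(C)[C@H](CCC(C)(C)O)Cc1c(O)cc(O)c2c(=O)cc(-c3ccc(O)cc3O)oc12 | target

**Step count**
Total: 18 steps. Longest linear sequence: 13 steps (5 → 6 → 7 → 9 → 10 → 13 → 15 → 17 → 22 → 23 → 24 → 25 → 26 → 27).

**Steps most likely to fail**

Step 8. The unsubstituted quinone methide 11 may condense with itself or alkylate the nitrogen of the amine catalyst faster than the enamine adds, or the enamine face may be poorly differentiated. The same C1''–C2'' bond and ring would then be made through a carbene-bound enolate instead of an enamine: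
- Setting out from aldehyde 10, oxidation with NaClO2/NaH2PO4/2-methylbut-2-ene in t-BuOH/H2O should give 5-methyl-5-(triethylsilyloxy)hexanoic acid F1.
- 1,1'-Carbonyldiimidazole in THF should convert it into 1-(1H-imidazol-1-yl)-5-methyl-5-(triethylsilyloxy)hexan-1-one F2.
- With a chiral aminoindanol-derived triazolium salt and K2CO3, the carbene should turn F2 into an enolate equivalent that adds to 11 (released from sulfone 4 by the same base) and lactonises with release of the carbene. This is the known carbene-catalysed formal [4+2] annulation of ortho-quinone methides to dihydrocoumarins, and it should give (3R)-5,7-bis(methoxymethoxy)-3-[3-methyl-3-(triethylsilyloxy)butyl]chroman-2-one F3.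
- i-Bu2AlH in CH2Cl2 at −78 °C would reduce F3 to lactol 13, where the route is rejoined.

Step 3. Ionisation of the benzylic position in acid may lead to Friedel–Crafts self-alkylation of the electron-rich ring (oligomers) or to partial loss of a MOM group. The sulfinate would then be introduced by elimination–addition under neutral conditions:
- Setting out from aldehyde 2, reductive amination with Me2NH and NaBH(OAc)3 in 1,2-dichloroethane should give the phenolic Mannich base 2-[(dimethylamino)methyl]-3,5-bis(methoxymethoxy)phenol F4.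
- MeI in acetone would quaternise it to 1-[2-hydroxy-4,6-bis(methoxymethoxy)phenyl]-N,N,N-trimethylmethanaminium iodide F5.
- Warming F5 with p-TolSO2Na in DMF should expel Me3N and add the sulfinate to the transient 11, giving sulfone 4, where the route is rejoined.

Step 18. Protonation of the isopropenyl group may compete with acetal cleavage, leading to ring closure onto the C7 hydroxyl, addition of methanol, or migration of the double bond to C2'' with loss of the stereocentre. The two kinds of protecting group would then be removed separately and without protic acid: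
- Setting out from 26, Bu4NF in THF should cleave the silyl ether to 2-[2,4-bis(methoxymethoxy)phenyl]-8-[(2R)-5-hydroxy-5-methyl-2-(prop-1-en-2-yl)hexyl]-5,7-bis(methoxymethoxy)-4H-chromen-4-one F6.
- ZnBr2 with n-PrSH in CH2Cl2 at 0 °C (transfer of the methoxymethyl groups to the soft thiol, expected within minutes) should then free the four phenols and give target 27.

**Further compounds**
F1 | step 8 | 5-methyl-5-(triethylsilyloxy)hexanoic acid | CC[Si](CC)(CC)OC(C)(C)CCCC(=O)O
F2 | step 8 | 1-(1H-imidazol-1-yl)-5-methyl-5-(triethylsilyloxy)hexan-1-one | CC[Si](CC)(CC)OC(C)(C)CCCC(=O)n1ccnc1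
F3 | step 8 | (3R)-5,7-bis(methoxymethoxy)-3-[3-methyl-3-(triethylsilyloxy)butyl]chroman-2-one | O=C1Oc2cc(OCOC)cc(OCOC)c2C[C@H]1CCC(C)(C)O[Si](CC)(CC)CC
F4 | step 3 | 2-[(dimethylamino)methyl]-3,5-bis(methoxymethoxy)phenol | CN(C)Cc1c(O)cc(OCOC)cc1OCOC
F5 | step 3 | 1-[2-hydroxy-4,6-bis(methoxymethoxy)phenyl]-N,N,N-trimethylmethanaminium iodide | C[N+](C)(C)Cc1c(O)cc(OCOC)cc1OCOC.[I-]
F6 | step 18 | 2-[2,4-bis(methoxymethoxy)phenyl]-8-[(2R)-5-hydroxy-5-methyl-2-(prop-1-en-2-yl)hexyl]-5,7-bis(methoxymethoxy)-4H-chromen-4-one | C=C(C)[C@H](CCC(C)(C)O)Cc1c(OCOC)cc(OCOC)c2c(=O)cc(-c3ccc(OCOC)cc3OCOC)oc12
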